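Numbering: oxepane O1, C2 (quaternary), C3 (carbinol), C4, C5, C6 (alkylidene carbon), C7 (OCH2); exocyclic C8 and C9 (CH2OH); side chain C1'–C5' (C4' bears methyl, C5' is the ketone).
Enabling feature: ring carbons C3 and C6 both derive from carbonyl carbons and stand 1,4 to each other. The oxepane is therefore a disguised oxepane-3,6-dione whose C4–C5 bond joins two enolate α-carbons, and quaternary C2 leaves the C3 ketone only one direction of enolisation.
Retrosynthetic cuts: the C5'–alkenyl bond, then C6=C8, then C4–C5 (this opens the ring to an acyclic ether diketone), then O1–C7, C3–C4 and C2–C1'.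
Forward: fragment 1 (the C1'–C5' allylic bromide) is joined to fragment 2 (the lactate acetal) at C2–C1'. The ether diketone is then built, the only ring closes at C4–C5, and C8–C9 and the enone terminus are added last.
Stereochemistry: C4' comes from the (S)-Roche ester and C2 from (R)-lactic acid by self-regeneration of the stereocentre. C3 is set by reagent-controlled CBS reduction, the C6=C8 geometry by the stabilised-ylide Wittig reaction, and the enone geometry by syn carboalumination.

Key step: step 13

Remark: TBS = tert-butyldimethylsilyl and TBDPS = tert-butyldiphenylsilyl. The C5' carbinol centre made in step 21 is assumed to need no control because step 22 turns it into the ketone, so 30 is carried as a mixture of epimers.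

Step 1
Reactants: 1 methyl (S)-3-hydroxy-2-methylpropanoate (Roche ester)
Product: 2 methyl (S)-3-(TBS-oxy)-2-methylpropanoate
Conditions: TBSCl (1.1 equiv), imidazole (1.5 equiv), CH2Cl2, 0 °C → rt
Reagents that add atoms: tert-butyldimethylsilyl chloride, CC(C)(C)[Si](C)(C)Cl
Why: Imidazole-promoted silylation of a primary alcohol is routine, does not touch the C4' stereocentre and gives an ether that withstands the hydride, enolate, Grignard and ozone chemistry ahead.

Step 2
Reactants: 2 methyl (S)-3-(TBS-oxy)-2-methylpropanoate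
Product: 3 (S)-3-(TBS-oxy)-2-methylpropanal
Conditions: iBu2AlH (1.05 equiv), CH2Cl2, −78 °C; aq potassium sodium tartrate
Reagents that add atoms: none
Why: Partial reduction of an ester to the aldehyde with one equivalent of iBu2AlH at −78 °C is routine for this protected Roche ester, and the configurationally labile aldehyde is used at once.

Step 3
Reactants: 3 (S)-3-(TBS-oxy)-2-methylpropanal
Product: 4 ethyl (2E,4R)-5-(TBS-oxy)-4-methylpent-2-enoate
Conditions: Ph3P=CHCO2Et (1.2 equiv), CH2Cl2, rt
Reagents that add atoms: (carbethoxymethylene)triphenylphosphorane, CCOC(=O)C=P(c1ccccc1)(c1ccccc1)c1ccccc1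
Why: The Wittig reaction of a stabilised ylide with an aldehyde gives the (E)-enoate under neutral conditions that do not epimerise the α-branched aldehyde.

Step 4
Reactants: 4 ethyl (2E,4R)-5-(TBS-oxy)-4-methylpent-2-enoate
Product: 5 (2E,4R)-5-(TBS-oxy)-4-methylpent-2-en-1-ol
Conditions: iBu2AlH (2.3 equiv), CH2Cl2, −78 → −20 °C
Reagents that add atoms: none
Why: Excess iBu2AlH reduces a conjugated ester in 1,2-fashion to the allylic alcohol and leaves the alkene and the silyl ether alone.

Step 5
Reactants: 5 (2E,4R)-5-(TBS-oxy)-4-methylpent-2-en-1-ol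
Product: 6 (2E,4R)-1-bromo-5-(TBS-oxy)-4-methylpent-2-ene
Conditions: CBr4 (1.2 equiv), PPh3 (1.25 equiv), CH2Cl2, 0 °C
Reagents that add atoms: carbon tetrabromide, BrC(Br)(Br)Br
Why: The Appel reaction turns the primary allylic alcohol into the bromide by SN2 displacement under almost neutral conditions, so the (E)-alkene and the silyl ether are kept.

Step 6
Reactants: 7 (R)-lactic acid
Product: 8 (2R,5R)-2-tert-butyl-5-methyl-1,3-dioxolan-4-one (cis)
Conditions: pivalaldehyde (1.3 equiv), p-TsOH·H2O (cat), pentane, reflux, Dean–Stark trap; crystallisation from pentane, −78 °C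
Reagents that add atoms: pivalaldehyde, CC(C)(C)C=O
Why: Acid-catalysed acetalisation with azeotropic removal of water favours the cis-dioxolanone, which crystallises pure, so the lactate stereocentre is copied onto the new acetal carbon (first half of the self-regeneration of stereocentres).

Step 7
Reactants: 8 (2R,5R)-2-tert-butyl-5-methyl-1,3-dioxolan-4-one; 6 (2E,4R)-1-bromo-5-(TBS-oxy)-4-methylpent-2-ene
Product: 10 (2R,5S)-2-tert-butyl-5-methyl-5-[(2E,4R)-5-(TBS-oxy)-4-methylpent-2-enyl]-1,3-dioxolan-4-one, via lithium enolate 9 (not isolated)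
Conditions: LiN(iPr)2 (1.05 equiv), THF, −78 °C; then 6, −78 → −30 °C
Reagents that add atoms: none
Why: In this enolate alkylation (second half of the self-regeneration of stereocentres) the planar enolate is attacked by the reactive allylic bromide in SN2 fashion on the face anti to the tert-butyl group, so the new C2–C1' bond takes the place of the former hydrogen and quaternary C2 is set as (S).

Step 8
Reactants: 10 (2R,5S)-2-tert-butyl-5-methyl-5-[(2E,4R)-5-(TBS-oxy)-4-methylpent-2-enyl]-1,3-dioxolan-4-one
Product: 11 (2R,5S)-2-tert-butyl-5-methyl-5-[(4R)-5-(TBS-oxy)-4-methylpentyl]-1,3-dioxolan-4-one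
Conditions: H2 (1 atm), PtO2 (3 mol %), EtOAc, rt
Reagents that add atoms: none
Why: Heterogeneous catalytic hydrogenation saturates the disubstituted alkene, and platinum is chosen over palladium because it causes less double-bond migration toward the allylic C4' stereocentre.

Step 9
Reactants: 11 (2R,5S)-2-tert-butyl-5-methyl-5-[(4R)-5-(TBS-oxy)-4-methylpentyl]-1,3-dioxolan-4-one
Product: 12 (2S,6R)-7-(TBS-oxy)-2-hydroxy-N-methoxy-N,2,6-trimethylheptanamide
Conditions: MeNH(OMe)·HCl (3 equiv), iPrMgCl (6 equiv), THF, −20 °C → rt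
Reagents that add atoms: N,O-dimethylhydroxylamine hydrochloride, CNOC.Cl
Why: In this Weinreb aminolysis the magnesium amide attacks the activated lactone-type carbonyl, the acetal falls apart with loss of pivalaldehyde, and the α-hydroxy Weinreb amide results in one operation with C2 untouched.

Step 10
Reactants: 12 (2S,6R)-7-(TBS-oxy)-2-hydroxy-N-methoxy-N,2,6-trimethylheptanamide; 13 3-bromo-2-methylprop-1-ene
Product: 14 (2S,6R)-7-(TBS-oxy)-N-methoxy-N,2,6-trimethyl-2-(2-methylprop-2-enyloxy)heptanamide
Conditions: NaH (1.5 equiv), 13 (2 equiv), Bu4NI (10 mol %), DMF, 0 °C → rt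
Reagents that add atoms: none
Why: Williamson etherification with NaH and a reactive unhindered allylic bromide under iodide catalysis is the usual way to alkylate tertiary α-hydroxy carbonyl compounds, and this amide has no α-hydrogen to lose.

Step 11
Reactants: 14 (2S,6R)-7-(TBS-oxy)-N-methoxy-N,2,6-trimethyl-2-(2-methylprop-2-enyloxy)heptanamide
Product: 15 (3S,7R)-8-(TBS-oxy)-3,7-dimethyl-3-(2-methylprop-2-enyloxy)octan-2-one
Conditions: MeMgBr (2 equiv), THF, 0 °C
Reagents that add atoms: methylmagnesium bromide, C[Mg]Br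
Why: In the Weinreb ketone synthesis the N-methoxy-N-methyl amide takes up a single methyl nucleophile and gives the methyl ketone (C3 and C4) on work-up without over-addition.

Step 12
Reactants: 15 (3S,7R)-8-(TBS-oxy)-3,7-dimethyl-3-(2-methylprop-2-enyloxy)octan-2-one
Product: 17 (3S,7R)-8-(TBS-oxy)-3,7-dimethyl-3-(2-oxopropoxy)octan-2-one, via secondary ozonide 16 (not isolated)
Conditions: O3, CH2Cl2, −78 °C; then PPh3 (1.2 equiv), −78 °C → rt
Reagents that add atoms: ozone, [O-][O+]=O
Why: Ozonolysis cleaves the only alkene, a 1,1-disubstituted one, to the C6 methyl ketone and formaldehyde, and the reductive work-up leaves the C3 ketone, the ether and the silyl ether intact.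

Step 13
Reactants: 17 (3S,7R)-8-(TBS-oxy)-3,7-dimethyl-3-(2-oxopropoxy)octan-2-one
Product: 19 (2S)-2-methyl-2-[(4R)-5-(TBS-oxy)-4-methylpentyl]oxepane-3,6-dione, via bis(lithium enolate) 18 (not isolated)
Conditions: LiN(iPr)2 (2.6 equiv), THF, −78 °C, 17 added over 2 h (final 0.005 M); then CuCl2 (3.0 equiv) in DMF, −78 → 0 °C
Reagents that add atoms: none
Why: Slow addition of 17 to excess LiN(iPr)2 takes one proton from each methyl group, because the C3 ketone has no other α-hydrogen (C2 is quaternary) and the C6 ketone is deprotonated kinetically at the open C5 methyl rather than at C7, which lies next to the bulky tertiary alkoxy group. Divalent copper removes one electron from one enolate, the resulting α-keto radical (free or copper-bound) attacks the terminal carbon of the neighbouring enolate, and a second one-electron oxidation gives the 1,4-diketone and two CuCl. The closest known reaction type is the CuCl2-mediated oxidative coupling of ketone lithium enolates to 1,4-diketones, whose intramolecular form is established for tethered bis-enolates that close smaller rings, so the same reaction is run here on a longer tether that contains an ether oxygen. The oxepane closes in a 7-endo-trig mode, since both carbons of the accepting C5=C6 enolate bond end up in the ring, and the fully substituted C2 compresses the tether and brings C4 and C5 together. No stereocentre is formed, and C2 and C4' cannot be scrambled because neither carries an acidic hydrogen. The step needs double enolisation to be faster than the six-membered aldol of the mono-enolate and ring closure to be faster than dimerisation, which inverse addition to excess base at −78 °C and high dilution are meant to secure.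

Step 14
Reactants: 19 (2S)-2-methyl-2-[(4R)-5-(TBS-oxy)-4-methylpentyl]oxepane-3,6-dione
Product: 20 ethyl (E)-{(2S)-2-methyl-2-[(4R)-5-(TBS-oxy)-4-methylpentyl]-3-oxooxepan-6-ylidene}acetate (plan numbering; ester carbon anti to C7)
Conditions: Ph3P=CHCO2Et (1.5 equiv), toluene, 80 °C
Reagents that add atoms: (carbethoxymethylene)triphenylphosphorane, CCOC(=O)C=P(c1ccccc1)(c1ccccc1)c1ccccc1
Why: The Wittig reaction of the stabilised ylide should take place only at the unhindered, inductively activated C6 ketone because the C3 ketone is shielded by quaternary C2, and as with other α-alkoxy ketones the alkoxy-bearing flank C7 should act as the large group so that the ester ends up anti to it, which is the (E)-geometry of the target.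

Step 15
Reactants: 20 ethyl (E)-{(2S)-2-methyl-2-[(4R)-5-(TBS-oxy)-4-methylpentyl]-3-oxooxepan-6-ylidene}acetate
Product: 21 ethyl (E)-{(2S,3R)-3-hydroxy-2-methyl-2-[(4R)-5-(TBS-oxy)-4-methylpentyl]oxepan-6-ylidene}acetate
Conditions: (S)-Me-CBS oxazaborolidine (C18H20BNO, 0.3 equiv), BH3·SMe2 (1.0 equiv), toluene, −30 °C; MeOH then water
Reagents that add atoms: none
Why: In the Corey–Bakshi–Shibata reduction the (S)-oxazaborolidine binds the ketone with quaternary C2 as the large and C4H2 as the small substituent and delivers hydride to the face that gives the (3R)-alcohol (hydroxyl cis to the C2 methyl), while the conjugated ester is inert to borane at this temperature.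

Step 16
Reactants: 21 ethyl (E)-{(2S,3R)-3-hydroxy-2-methyl-2-[(4R)-5-(TBS-oxy)-4-methylpentyl]oxepan-6-ylidene}acetate
Product: 22 (2S,3R,6E)-6-(2-hydroxyethylidene)-2-methyl-2-[(4R)-5-(TBS-oxy)-4-methylpentyl]oxepan-3-ol
Conditions: iBu2AlH (3.5 equiv), CH2Cl2, −78 °C
Reagents that add atoms: none
Why: Excess iBu2AlH first deprotonates the free C3 hydroxyl and then reduces the conjugated ester in 1,2-fashion to the primary allylic alcohol with the alkene geometry retained.

Step 17
Reactants: 22 (2S,3R,6E)-6-(2-hydroxyethylidene)-2-methyl-2-[(4R)-5-(TBS-oxy)-4-methylpentyl]oxepan-3-ol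
Product: 23 (2S,3R,6E)-6-[2-(TBDPS-oxy)ethylidene]-2-methyl-2-[(4R)-5-(TBS-oxy)-4-methylpentyl]oxepan-3-ol
Conditions: TBDPSCl (1.05 equiv), imidazole (2 equiv), CH2Cl2, 0 °C
Reagents that add atoms: tert-butyldiphenylsilyl chloride, CC(C)(C)[Si](Cl)(c1ccccc1)c1ccccc1
Why: Sterically selective silylation lets the bulky chlorosilane react with the primary allylic alcohol and leaves free the secondary C3 hydroxyl next to quaternary C2.

Step 18
Reactants: 23 (2S,3R,6E)-6-[2-(TBDPS-oxy)ethylidene]-2-methyl-2-[(4R)-5-(TBS-oxy)-4-methylpentyl]oxepan-3-ol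
Product: 24 (2S,3R,6E)-6-[2-(TBDPS-oxy)ethylidene]-2-[(4R)-5-hydroxy-4-methylpentyl]-2-methyloxepan-3-ol
Conditions: pyridinium p-toluenesulfonate (0.3 equiv), EtOH, rt → 40 °C
Reagents that add atoms: none
Why: Mild acid-catalysed solvolysis removes a primary TBS ether much faster than a TBDPS ether, a well-used orthogonality that also spares the allylic ether and the alkene.

Step 19
Reactants: 24 (2S,3R,6E)-6-[2-(TBDPS-oxy)ethylidene]-2-[(4R)-5-hydroxy-4-methylpentyl]-2-methyloxepan-3-ol
Product: 25 (2R)-5-{(2S,3R,6E)-6-[2-(TBDPS-oxy)ethylidene]-3-hydroxy-2-methyloxepan-2-yl}-2-methylpentanal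
Conditions: 2,2,6,6-tetramethylpiperidin-1-oxyl (TEMPO, 10 mol %), PhI(OAc)2 (1.2 equiv), CH2Cl2, rt
Reagents that add atoms: none
Why: The oxoammonium-catalysed TEMPO/PhI(OAc)2 oxidation is selective for primary over hindered secondary alcohols and stops at the aldehyde without epimerising C4'.

Step 20
Reactants: 26 3-methylbut-1-yne
Product: 28 (E)-1-iodo-2,3-dimethylbut-1-ene, via alkenyldimethylalane 27 (not isolated)
Conditions: AlMe3 (2 equiv), Cp2ZrCl2 (0.25 equiv), CH2Cl2, 0 °C → rt; then I2 (1.2 equiv), THF, −30 → 0 °C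
Reagents that add atoms: trimethylaluminium, C[Al](C)C; iodine, [I][I]
Why: The zirconium-catalysed Negishi carboalumination adds methyl and aluminium syn across the terminal alkyne with methyl at the internal carbon, and iodinolysis with retention gives the (E)-alkenyl iodide that carries the enone geometry.

Step 21
Reactants: 28 (E)-1-iodo-2,3-dimethylbut-1-ene; 25 (2R)-5-{(2S,3R,6E)-6-[2-(TBDPS-oxy)ethylidene]-3-hydroxy-2-methyloxepan-2-yl}-2-methylpentanal
Product: 30 (3E,6R)-9-{(2S,3R,6E)-6-[2-(TBDPS-oxy)ethylidene]-3-hydroxy-2-methyloxepan-2-yl}-2,3,6-trimethylnon-3-en-5-ol (C5' epimers), via alkenyllithium 29 (not isolated)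
Conditions: 28 (2.5 equiv), tBuLi (5 equiv), Et2O, −78 °C; then 25, −78 °C
Reagents that add atoms: none
Why: Iodine–lithium exchange with retention of alkene geometry is followed by 1,2-addition of the alkenyllithium to the aldehyde at −78 °C, where one extra equivalent is spent on the free C3 hydroxyl and the new carbinol centre needs no control.

Step 22
Reactants: 30 (3E,6R)-9-{(2S,3R,6E)-6-[2-(TBDPS-oxy)ethylidene]-3-hydroxy-2-methyloxepan-2-yl}-2,3,6-trimethylnon-3-en-5-ol
Product: 31 (3E,6R)-9-{(2S,3R,6E)-6-[2-(TBDPS-oxy)ethylidene]-3-hydroxy-2-methyloxepan-2-yl}-2,3,6-trimethylnon-3-en-5-one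
Conditions: MnO2 (activated, 20 equiv), CH2Cl2, rt
Reagents that add atoms: none
Why: MnO2 oxidises only the allylic secondary alcohol, so the saturated C3 hydroxyl survives, and the neutral heterogeneous conditions spare the epimerisable C4' centre next to the new ketone.

Step 23
Reactants: 31 (3E,6R)-9-{(2S,3R,6E)-6-[2-(TBDPS-oxy)ethylidene]-3-hydroxy-2-methyloxepan-2-yl}-2,3,6-trimethylnon-3-en-5-one
Product: 32 montanol, (3E,6R)-9-[(2S,3R,6E)-3-hydroxy-6-(2-hydroxyethylidene)-2-methyloxepan-2-yl]-2,3,6-trimethylnon-3-en-5-one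
Conditions: Bu4NF (2 equiv), AcOH (2 equiv), THF, 0 °C → rt
Reagents that add atoms: none
Why: Fluoride-mediated desilylation buffered with acetic acid frees the primary allylic alcohol without base-induced epimerisation at C4' or conjugate addition to the enone.

Compound list
1 | methyl (S)-3-hydroxy-2-methylpropanoate (Roche ester) | OC[C@H](C)C(=O)OC | starting material
2 | methyl (S)-3-(TBS-oxy)-2-methylpropanoate | CC(C)(C)[Si](C)(C)OC[C@H](C)C(=O)OC | intermediate
3 | (S)-3-(TBS-oxy)-2-methylpropanal | CC(C)(C)[Si](C)(C)OC[C@H](C)C=O | intermediate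
4 | ethyl (2E,4R)-5-(TBS-oxy)-4-methylpent-2-enoate | CC(C)(C)[Si](C)(C)OC[C@H](C)/C=C/C(=O)OCC | intermediate
5 | (2E,4R)-5-(TBS-oxy)-4-methylpent-2-en-1-ol | CC(C)(C)[Si](C)(C)OC[C@H](C)/C=C/CO | intermediate
6 | (2E,4R)-1-bromo-5-(TBS-oxy)-4-methylpent-2-ene | CC(C)(C)[Si](C)(C)OC[C@H](C)/C=C/CBr | intermediate
7 | (R)-lactic acid | C[C@@H](O)C(=O)O | starting material
8 | (2R,5R)-2-tert-butyl-5-methyl-1,3-dioxolan-4-one (cis) | C[C@H]1O[C@@H](C(C)(C)C)OC1=O | intermediate
9 | lithium enolate of 8 | CC1=C(O[Li])O[C@H](C(C)(C)C)O1 | intermediate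
10 | (2R,5S)-2-tert-butyl-5-methyl-5-[(2E,4R)-5-(TBS-oxy)-4-methylpent-2-enyl]-1,3-dioxolan-4-one | CC(C)(C)[Si](C)(C)OC[C@H](C)/C=C/C[C@]1(C)O[C@@H](C(C)(C)C)OC1=O | intermediate
11 | (2R,5S)-2-tert-butyl-5-methyl-5-[(4R)-5-(TBS-oxy)-4-methylpentyl]-1,3-dioxolan-4-one | CC(C)(C)[Si](C)(C)OC[C@H](C)CCC[C@]1(C)O[C@@H](C(C)(C)C)OC1=O | intermediate
12 | (2S,6R)-7-(TBS-oxy)-2-hydroxy-N-methoxy-N,2,6-trimethylheptanamide | CC(C)(C)[Si](C)(C)OC[C@H](C)CCC[C@](C)(O)C(=O)N(C)OC | intermediate
13 | 3-bromo-2-methylprop-1-ene | C=C(C)CBr | starting material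
14 | (2S,6R)-7-(TBS-oxy)-N-methoxy-N,2,6-trimethyl-2-(2-methylprop-2-enyloxy)heptanamide | CC(C)(C)[Si](C)(C)OC[C@H](C)CCC[C@](C)(OCC(C)=C)C(=O)N(C)OC | intermediate
15 | (3S,7R)-8-(TBS-oxy)-3,7-dimethyl-3-(2-methylprop-2-enyloxy)octan-2-one | CC(C)(C)[Si](C)(C)OC[C@H](C)CCC[C@](C)(OCC(C)=C)C(C)=O | intermediate
16 | secondary ozonide (1,2,4-trioxolane) of 15, epimers at the trioxolane carbon | CC(C)(C)[Si](C)(C)OC[C@H](C)CCC[C@](C)(OCC1(C)OCOO1)C(C)=O | intermediate
17 | (3S,7R)-8-(TBS-oxy)-3,7-dimethyl-3-(2-oxopropoxy)octan-2-one | CC(C)(C)[Si](C)(C)OC[C@H](C)CCC[C@](C)(OCC(C)=O)C(C)=O | intermediate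
18 | bis(lithium enolate) of 17 (C3=C4 and C6=C5) | CC(C)(C)[Si](C)(C)OC[C@H](C)CCC[C@](C)(OCC(=C)O[Li])C(=C)O[Li] | intermediate
19 | (2S)-2-methyl-2-[(4R)-5-(TBS-oxy)-4-methylpentyl]oxepane-3,6-dione | CC(C)(C)[Si](C)(C)OC[C@H](C)CCC[C@]1(C)OCC(=O)CCC1=O | intermediate
20 | ethyl (E)-{(2S)-2-methyl-2-[(4R)-5-(TBS-oxy)-4-methylpentyl]-3-oxooxepan-6-ylidene}acetate | CC(C)(C)[Si](C)(C)OC[C@H](C)CCC[C@]1(C)OC/C(=C/C(=O)OCC)CCC1=O | intermediate
21 | ethyl (E)-{(2S,3R)-3-hydroxy-2-methyl-2-[(4R)-5-(TBS-oxy)-4-methylpentyl]oxepan-6-ylidene}acetate | CC(C)(C)[Si](C)(C)OC[C@H](C)CCC[C@]1(C)OC/C(=C/C(=O)OCC)CC[C@H]1O | intermediate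
22 | (2S,3R,6E)-6-(2-hydroxyethylidene)-2-methyl-2-[(4R)-5-(TBS-oxy)-4-methylpentyl]oxepan-3-ol | CC(C)(C)[Si](C)(C)OC[C@H](C)CCC[C@]1(C)OC/C(=C/CO)CC[C@H]1O | intermediate
23 | (2S,3R,6E)-6-[2-(TBDPS-oxy)ethylidene]-2-methyl-2-[(4R)-5-(TBS-oxy)-4-methylpentyl]oxepan-3-ol | CC(C)(C)[Si](C)(C)OC[C@H](C)CCC[C@]1(C)OC/C(=C/CO[Si](c2ccccc2)(c2ccccc2)C(C)(C)C)CC[C@H]1O | intermediate
24 | (2S,3R,6E)-6-[2-(TBDPS-oxy)ethylidene]-2-[(4R)-5-hydroxy-4-methylpentyl]-2-methyloxepan-3-ol | OC[C@H](C)CCC[C@]1(C)OC/C(=C/CO[Si](c2ccccc2)(c2ccccc2)C(C)(C)C)CC[C@H]1O | intermediate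
25 | (2R)-5-{(2S,3R,6E)-6-[2-(TBDPS-oxy)ethylidene]-3-hydroxy-2-methyloxepan-2-yl}-2-methylpentanal | O=C[C@H](C)CCC[C@]1(C)OC/C(=C/CO[Si](c2ccccc2)(c2ccccc2)C(C)(C)C)CC[C@H]1O | intermediate
26 | 3-methylbut-1-yne | C#CC(C)C | starting material
27 | (E)-(2,3-dimethylbut-1-enyl)dimethylalane | C/C(=C\[Al](C)C)C(C)C | intermediate
28 | (E)-1-iodo-2,3-dimethylbut-1-ene | C/C(=C\I)C(C)C | intermediate
29 | (E)-2,3-dimethylbut-1-enyllithium | C/C(=C\[Li])C(C)C | intermediate
30 | (3E,6R)-9-{(2S,3R,6E)-6-[2-(TBDPS-oxy)ethylidene]-3-hydroxy-2-methyloxepan-2-yl}-2,3,6-trimethylnon-3-en-5-ol, C5' epimers | C/C(=C\C(O)[C@H](C)CCC[C@]1(C)OC/C(=C/CO[Si](c2ccccc2)(c2ccccc2)C(C)(C)C)CC[C@H]1O)C(C)C | intermediate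
31 | (3E,6R)-9-{(2S,3R,6E)-6-[2-(TBDPS-oxy)ethylidene]-3-hydroxy-2-methyloxepan-2-yl}-2,3,6-trimethylnon-3-en-5-one | C/C(=C\C(=O)[C@H](C)CCC[C@]1(C)OC/C(=C/CO[Si](c2ccccc2)(c2ccccc2)C(C)(C)C)CC[C@H]1O)C(C)C | intermediate
32 | montanol | C/C(=C\C(=O)[C@H](C)CCC[C@]1(C)OC/C(=C/CO)CC[C@H]1O)C(C)C | target

Total step count: 23.
Longest linear sequence: 21 steps, from 1 to 32 through steps 1–5, 7–19 and 21–23.

Steps most likely to fail

Step 13 (ring closure).
- What may go wrong: the mono-enolate may close to the six-membered aldol before the second deprotonation. Part of the C6 ketone may enolise toward C7. Intermolecular coupling or α-chlorination by CuCl2 may compete with the seven-membered closure.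
- Fallback, from 17 back to 19: the diketone is added to premixed LiN(iPr)2 and Me3SiCl in THF at −78 °C (internal quench), so each enolate is silylated as it forms.
- This should give the bis(trimethylsilyl enol ether) F1, a neutral compound whose regiochemistry can be checked and which can be freed of isomers.
- F1 is then oxidised with (NH4)2Ce(NO3)6 and NaHCO3 in MeCN at high dilution. This is the known oxidative coupling of silyl enol ethers by tetravalent cerium through an enol-ether radical cation. It forms the same C4–C5 bond in the absence of base and returns to the route at 19.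

Step 14 (olefination).
- What may go wrong: the ylide may discriminate poorly between the C5 and C7 flanks of the ring ketone. The reaction may also be slow at the temperature the stabilised ylide needs.
- Fallback, from 19 back to 20: kinetic stereoselection is given up in favour of separation and recycling. Compound 19 is olefinated with (EtO)2P(O)CH2CO2Et and NaH in THF at 0 °C (Horner–Wadsworth–Emmons reaction), and the geometric isomers are separated by chromatography.
- The (E)-isomer is 20 and rejoins the route there.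
- The unwanted (Z)-enoate F2 is cleaved with O3 and then PPh3. This regenerates 19 for another pass, so the material converges on 20.

Step 10 (etherification).
- What may go wrong: O-alkylation of the hindered tertiary alkoxide may be sluggish, and the N-methoxy amide may break down under the strongly basic conditions.
- Fallback, from 12 back to 17: excess MeMgBr converts the unprotected hydroxy amide into the α-hydroxy methyl ketone F3.
- Rh2(OAc)4-catalysed O–H insertion of 1-diazopropan-2-one (slow addition, CH2Cl2, rt) then installs the acetonyl ether under neutral conditions through a rhodium carbenoid.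
- This gives 17 directly and bypasses 14, 15 and the ozonolysis.

Further compounds
F1 | step 13 | bis(trimethylsilyl enol ether) of 17 (C3=C4 and C6=C5) | CC(C)(C)[Si](C)(C)OC[C@H](C)CCC[C@](C)(OCC(=C)O[Si](C)(C)C)C(=C)O[Si](C)(C)C
F2 | step 14 | ethyl (Z)-{(2S)-2-methyl-2-[(4R)-5-(TBS-oxy)-4-methylpentyl]-3-oxooxepan-6-ylidene}acetate | CC(C)(C)[Si](C)(C)OC[C@H](C)CCC[C@]1(C)OC/C(=C\C(=O)OCC)CCC1=O
F3 | step 10 | (3S,7R)-8-(TBS-oxy)-3-hydroxy-3,7-dimethyloctan-2-one | CC(C)(C)[Si](C)(C)OC[C@H](C)CCC[C@](C)(O)C(C)=O
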